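**Retrosynthetic overview**

1. Ring B (butenolide) is made last: the C-11'–O bond is cut back to the C-19' carboxylate of the complete polyene, so the forward step is an oxidative closure of the C-19' acid onto C-11'.
2. Polyene: C-11=C-12 by Wittig reaction (C15 phosphonium salt carrying ring C plus a C26 ester-aldehyde); C-10'–C-11' by Heck coupling (2-substituted acrylate carrying ring A plus an iodotetraenal from the C10 dialdehyde).
3. Ring C half: (3R)-3-hydroxy-β-ionone from 3-hydroxy-α-ionone by double-bond migration. Ring A half: 7,8-dihydro-α-ionone with C-19' brought in as CO. Both 3-hydroxyls come from allylic oxidation, then reduction.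
4. Rings A and C: one proton-initiated cation–olefin cyclisation of pseudoionone to α-ionone (the laboratory form of the lycopene cyclase reaction) supplies both halves.
5. Ring order: A and C together in step 1, B in the final step 17.

Assumption: carotenoid numbering is used; the target is (3R,3'R,6'R)-3,3'-dihydroxy-7',8'-dihydro-β,ε-caroten-19',11'-olide with an all-E chain and a (Z)-ylidene lactone, as the SMILES encodes (ring A = ε-ring, ring B = butenolide, ring C = β-ring).

**Route**

Step 1
Reactants: 1 pseudoionone ((3E,5E)-6,10-dimethylundeca-3,5,9-trien-2-one)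
Product: 2 rac-α-ionone ((E)-4-(2,6,6-trimethylcyclohex-2-en-1-yl)but-3-en-2-one)
Conditions: 85% H3PO4, toluene, 30 °C
Reagents that add atoms: none
Why: proton-initiated cation–olefin cyclisation: the C-1 tertiary cation is captured by the C-5/C-6 alkene and H3PO4 gives kinetic loss of H-4, i.e. the ε-type ring, with C-6 formed racemic (resolved in steps 6 and 13).

Step 2
Reactants: 2 rac-α-ionone
Product: 3 rac-α-ionone ethylene ketal (2-methyl-2-[(E)-2-(2,6,6-trimethylcyclohex-2-en-1-yl)ethenyl]-1,3-dioxolane)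
Conditions: Me3SiOCH2CH2OSiMe3, TMSOTf (1 mol%), CH2Cl2, −78 °C
Reagents that add atoms: 1,2-bis(trimethylsilyloxy)ethane, C[Si](C)(C)OCCO[Si](C)(C)C
Why: Noyori ketalisation masks the side-chain ketone without moving the C-7/C-8 alkene, so that only the ring carbonyl is present at the reduction in step 4.

Step 3
Reactants: 3 rac-α-ionone ethylene ketal
Product: 4 rac-3-oxo-α-ionone ethylene ketal (3,5,5-trimethyl-4-[(E)-2-(2-methyl-1,3-dioxolan-2-yl)ethenyl]cyclohex-2-en-1-one)
Conditions: tBuOOH (5 equiv), Pd(OH)2/C (5 mol%), K2CO3 (0.25 equiv), CH2Cl2, 4 °C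
Reagents that add atoms: tert-butyl hydroperoxide, CC(C)(C)OO
Why: radical allylic oxidation (hydrogen abstraction at the unhindered ring CH2 at C-3, the position the ring hydroxylases attack) gives the conjugated enone, as is known for α-ionone-type rings.

Step 4
Reactants: 4 rac-3-oxo-α-ionone ethylene ketal
Product: 5 3-hydroxy-α-ionone ethylene ketal (racemic cis/trans mixture)
Conditions: NaBH4, CeCl3·7H2O, MeOH, −20 °C
Reagents that add atoms: none
Why: Luche 1,2-reduction of the enone; the C-3 carbinol is formed without control on purpose, because C-6 is erased in step 5 and C-3 is resolved in step 6.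

Step 5
Reactants: 5 3-hydroxy-α-ionone ethylene ketal
Product: 7 rac-3-hydroxy-β-ionone ((E)-4-(4-hydroxy-2,6,6-trimethylcyclohex-1-en-1-yl)but-3-en-2-one), via rac-3-hydroxy-α-ionone 6 (not isolated)
Conditions: PPTS, acetone/H2O, 25 °C; then KOH (0.2 equiv), MeOH, 40 °C
Reagents that add atoms: water, O
Why: acetal hydrolysis, then base-catalysed double-bond migration through the extended dienolate (deprotonation at C-6) into conjugation with the enone, which turns the ε-type ring into the β-ring and removes the C-6 stereocentre while C-3 is untouched.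

Step 6
Reactants: 7 rac-3-hydroxy-β-ionone
Product: 8 (3R)-3-acetoxy-β-ionone ((1R)-3,5,5-trimethyl-4-[(E)-3-oxobut-1-en-1-yl]cyclohex-3-en-1-yl acetate)
Conditions: lipase PS (Burkholderia cepacia lipase), vinyl acetate, tBuOMe, 30 °C, to 50% conversion
Reagents that add atoms: vinyl acetate, CC(=O)OC=C
Why: lipase-catalysed kinetic resolution by transesterification, a resolution established for 3-hydroxy-β-ionone; by Kazlauskas' rule (C-2 arm with the gem-dimethyl group as the large group) the (3R)-alcohol is acylated and is separated from the (3S)-alcohol by chromatography.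

Step 7
Reactants: 8 (3R)-3-acetoxy-β-ionone
Product: 9 (1R)-4-[(1E)-3-hydroxy-3-methylpenta-1,4-dien-1-yl]-3,5,5-trimethylcyclohex-3-en-1-ol (C-9 epimers)
Conditions: CH2=CHMgBr (3.3 equiv), THF, −20 → 0 °C; aq NH4Cl
Reagents that add atoms: vinylmagnesium bromide, C=C[Mg]Br
Why: Grignard 1,2-addition to the dienone carbonyl, with two further equivalents cleaving the acetate; the C-9 carbinol configuration is irrelevant because it is lost in step 8.

Step 8
Reactants: 9 (3R)-vinyl carbinol
Product: 10 [(2E,4E)-5-[(4R)-4-hydroxy-2,6,6-trimethylcyclohex-1-en-1-yl]-3-methylpenta-2,4-dien-1-yl]triphenylphosphonium bromide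
Conditions: PPh3·HBr, MeOH, 0 → 25 °C
Reagents that add atoms: triphenylphosphine hydrobromide, [Br-].[PH+](c1ccccc1)(c1ccccc1)c1ccccc1
Why: ionisation of the tertiary bis-allylic alcohol and capture of the pentadienyl cation by PPh3 at the unhindered terminus (allylic substitution with transposition), the standard entry to C15 Wittig salts; the non-allylic 3-OH is not touched.

Step 9
Reactants: 2 rac-α-ionone
Product: 11 rac-7,8-dihydro-α-ionone (4-(2,6,6-trimethylcyclohex-2-en-1-yl)butan-2-one)
Conditions: H2 (1 atm), RhCl(PPh3)3 (2 mol%), toluene/EtOH, 25 °C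
Reagents that add atoms: none
Why: homogeneous hydrogenation selects the disubstituted enone C-7/C-8 alkene over the hindered trisubstituted ring alkene and gives the saturated C-7'/C-8' link of ring A.

Step 10
Reactants: 11 rac-7,8-dihydro-α-ionone
Product: 12 rac-4-(2,6,6-trimethylcyclohex-2-en-1-yl)but-1-en-2-yl trifluoromethanesulfonate
Conditions: LiN(iPr)2, THF, −78 °C; then PhNTf2, −78 → 0 °C
Reagents that add atoms: N-phenylbis(trifluoromethanesulfonimide), O=S(=O)(N(c1ccccc1)S(=O)(=O)C(F)(F)F)C(F)(F)F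
Why: kinetic deprotonation of the methyl ketone at CH3 and O-triflation of the less substituted enolate (enol triflate formation); this CH3 becomes C-10'.

Step 11
Reactants: 12 vinyl triflate
Product: 13 rac-methyl 2-methylidene-4-(2,6,6-trimethylcyclohex-2-en-1-yl)butanoate
Conditions: Pd(OAc)2 (3 mol%), PPh3 (6 mol%), CO (1 atm), MeOH, Et3N, DMF, 40 °C
Reagents that add atoms: carbon monoxide, [C-]#[O+]; methanol, CO
Why: palladium-catalysed methoxycarbonylation of the vinyl triflate installs C-19' directly at the carboxylic acid oxidation level and gives a 2-substituted acrylate.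

Step 12
Reactants: 13 rac-acrylate
Product: 14 rac-methyl 2-methylidene-4-(2,6,6-trimethyl-4-oxocyclohex-2-en-1-yl)butanoate
Conditions: tBuOOH (5 equiv), Pd(OH)2/C (5 mol%), K2CO3 (0.25 equiv), CH2Cl2, 4 °C
Reagents that add atoms: tert-butyl hydroperoxide, CC(C)(C)OO
Why: the same radical allylic oxidation as in step 3; the CH2 next to the electron-poor acrylate is far less prone to hydrogen abstraction than the ring C-3' methylene.

Step 13
Reactants: 14 rac-enone
Product: 15 methyl 4-[(1R,4R)-4-hydroxy-2,6,6-trimethylcyclohex-2-en-1-yl]-2-methylidenebutanoate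
Conditions: (S)-2-methyl-CBS-oxazaborolidine (0.2 equiv), catecholborane (0.55 equiv), toluene, −78 °C
Reagents that add atoms: none
Why: Corey–Bakshi–Shibata reduction run as a kinetic resolution: the catalyst delivers hydride to the enone face that gives (3'R) (alkene arm as the large group), and only in the (6'R)-enantiomer is this also the face anti to the axial C-1' methyl group, so the matched enantiomer is reduced to the trans-(3'R,6'R) alcohol while the (6'S)-enone is left and removed by chromatography.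

Step 14
Reactants: 16 (2E,4E,6E)-2,7-dimethylocta-2,4,6-trienedial
Product: 17 (2E,4E,6E,8E)-9-iodo-2,7-dimethylnona-2,4,6,8-tetraenal
Conditions: CrCl2 (4 equiv), CHI3 (1 equiv), 16 (3 equiv), THF/dioxane, 0 °C, dark
Reagents that add atoms: iodoform, IC(I)I
Why: Takai iodo-olefination gives the (E)-vinyl iodide and supplies C-11'; limiting iodoform against excess dialdehyde keeps the reaction at one end, and unreacted 16 is recovered.

Step 15
Reactants: 15 hydroxy acrylate; 17 iodotetraenal
Product: 18 methyl (2E,4E,6E,8E,10E)-2-{2-[(1R,4R)-4-hydroxy-2,6,6-trimethylcyclohex-2-en-1-yl]ethyl}-6,11-dimethyl-12-oxododeca-2,4,6,8,10-pentaenoate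
Conditions: Pd(OAc)2 (10 mol%), Bu4NCl, NaHCO3, DMF, 40 °C, dark
Reagents that add atoms: none
Why: Mizoroki–Heck coupling under ligand-free conditions: the alkenylpalladium adds to the acrylate CH2 and β-hydride elimination towards C-10' gives the conjugated dienoate with retention of the iodide geometry; the C-9'/C-10' geometry is of no consequence because step 17 equilibrates it.

Step 16
Reactants: 18 C26 ester-aldehyde; 10 C15 phosphonium bromide
Product: 19 methyl (3R,3'R,6'R)-3,3'-dihydroxy-7',8'-dihydro-β,ε-caroten-19'-oate (all-E chain; ester group trans to C-11')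
Conditions: NaOMe, MeOH/CH2Cl2, 0 → 25 °C; then reflux in EtOAc
Reagents that add atoms: none
Why: Wittig olefination forms C-11/C-12 (the standard coupling of a C15 salt with a polyenal, free hydroxyls tolerated), and heating converts the 11Z share into the all-E chain.

Step 17
Reactants: 19 C40 methyl ester
Product: 21 (3R,3'R,6'R)-3,3'-dihydroxy-7',8'-dihydro-β,ε-caroten-19',11'-olide (target), via potassium carboxylate 20 (not isolated)
Conditions: KOH (2.0 equiv), THF/MeOH/H2O, 40 °C; then pH 8 phosphate buffer, I2 (1.05 equiv), THF, 0 → 25 °C, dark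
Reagents that add atoms: potassium hydroxide, [K+].[OH-]
Why: Proposed new method: after routine saponification to 20, iodine takes two electrons from the electron-rich polyene (as in the known iodine- and NBS-mediated dehydrogenations of carotenoids to retro-dehydro compounds); attack of the tethered C-19' carboxylate at C-11' leaves the positive charge delocalised over the whole chain from C-12' to C-5, whereas attack at C-12' would strand it on the three-carbon acrylate unit, so 5-exo closure to the γ-lactone is favoured, and buffer-mediated loss of the now activated H-11' restores the polyene as the thermodynamically preferred (Z)-ylidene butenolide while iodine equilibrates the 9' and other chain double bonds, so that the 9'-geometry of 19 does not matter; closest known reaction type: iodolactonisation–dehydroiodination of (2Z)-2,4-dienoic acids to γ-ylidene butenolides.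

**Compound list**

1 | pseudoionone, (3E,5E)-6,10-dimethylundeca-3,5,9-trien-2-one | CC(C)=CCC/C(C)=C/C=C/C(C)=O | starting material
2 | rac-α-ionone | CC1=CCCC(C)(C)C1/C=C/C(C)=O | intermediate
3 | rac-α-ionone ethylene ketal | CC1=CCCC(C)(C)C1/C=C/C1(C)OCCO1 | intermediate
4 | rac-3-oxo-α-ionone ethylene ketal | CC1=CC(=O)CC(C)(C)C1/C=C/C1(C)OCCO1 | intermediate
5 | 3-hydroxy-α-ionone ethylene ketal (racemic, cis/trans mixture) | CC1=CC(O)CC(C)(C)C1/C=C/C1(C)OCCO1 | intermediate
6 | rac-3-hydroxy-α-ionone (cis/trans mixture, not isolated) | CC(=O)/C=C/C1C(C)=CC(O)CC1(C)C | intermediate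
7 | rac-3-hydroxy-β-ionone | CC(=O)/C=C/C1=C(C)CC(O)CC1(C)C | intermediate
8 | (3R)-3-acetoxy-β-ionone | CC(=O)/C=C/C1=C(C)C[C@@H](OC(C)=O)CC1(C)C | intermediate
9 | (1R)-4-[(1E)-3-hydroxy-3-methylpenta-1,4-dien-1-yl]-3,5,5-trimethylcyclohex-3-en-1-ol (C-9 epimers) | C=CC(C)(O)/C=C/C1=C(C)C[C@@H](O)CC1(C)C | intermediate
10 | [(2E,4E)-5-[(4R)-4-hydroxy-2,6,6-trimethylcyclohex-1-en-1-yl]-3-methylpenta-2,4-dien-1-yl]triphenylphosphonium bromide | [Br-].c1ccccc1[P+](c1ccccc1)(c1ccccc1)C/C=C(C)/C=C/C1=C(C)C[C@@H](O)CC1(C)C | intermediate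
11 | rac-7,8-dihydro-α-ionone | CC1=CCCC(C)(C)C1CCC(C)=O | intermediate
12 | rac-4-(2,6,6-trimethylcyclohex-2-en-1-yl)but-1-en-2-yl trifluoromethanesulfonate | CC1=CCCC(C)(C)C1CCC(=C)OS(=O)(=O)C(F)(F)F | intermediate
13 | rac-methyl 2-methylidene-4-(2,6,6-trimethylcyclohex-2-en-1-yl)butanoate | CC1=CCCC(C)(C)C1CCC(=C)C(=O)OC | intermediate
14 | rac-methyl 2-methylidene-4-(2,6,6-trimethyl-4-oxocyclohex-2-en-1-yl)butanoate | CC1=CC(=O)CC(C)(C)C1CCC(=C)C(=O)OC | intermediate
15 | methyl 4-[(1R,4R)-4-hydroxy-2,6,6-trimethylcyclohex-2-en-1-yl]-2-methylidenebutanoate | CC1=C[C@H](O)CC(C)(C)[C@H]1CCC(=C)C(=O)OC | intermediate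
16 | (2E,4E,6E)-2,7-dimethylocta-2,4,6-trienedial | O=C/C(C)=C/C=C/C=C(C)/C=O | starting material
17 | (2E,4E,6E,8E)-9-iodo-2,7-dimethylnona-2,4,6,8-tetraenal | I/C=C/C(C)=C/C=C/C=C(C)/C=O | intermediate
18 | methyl (2E,4E,6E,8E,10E)-2-{2-[(1R,4R)-4-hydroxy-2,6,6-trimethylcyclohex-2-en-1-yl]ethyl}-6,11-dimethyl-12-oxododeca-2,4,6,8,10-pentaenoate | CC1=C[C@H](O)CC(C)(C)[C@H]1CC/C(C(=O)OC)=C\C=C\C(C)=C\C=C\C=C(C)\C=O | intermediate
19 | methyl (3R,3'R,6'R)-3,3'-dihydroxy-7',8'-dihydro-β,ε-caroten-19'-oate (all-E, ester trans to C-11') | CC1=C[C@H](O)CC(C)(C)[C@H]1CC/C(C(=O)OC)=C\C=C\C(C)=C\C=C\C=C(C)\C=C\C=C(C)\C=C\C1=C(C)C[C@@H](O)CC1(C)C | intermediate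
20 | potassium (3R,3'R,6'R)-3,3'-dihydroxy-7',8'-dihydro-β,ε-caroten-19'-oate (not isolated) | [K+].CC1=C[C@H](O)CC(C)(C)[C@H]1CC/C(C(=O)[O-])=C\C=C\C(C)=C\C=C\C=C(C)\C=C\C=C(C)\C=C\C1=C(C)C[C@@H](O)CC1(C)C | intermediate
21 | (3R,3'R,6'R)-3,3'-dihydroxy-7',8'-dihydro-β,ε-caroten-19',11'-olide | CC1=C[C@H](O)CC(C)(C)[C@H]1CCC1=C/C(=C/C(C)=C/C=C/C=C(C)/C=C/C=C(C)/C=C/C2=C(C)C[C@@H](O)CC2(C)C)OC1=O | target

**Step count, longest linear sequence, risks**

Total: 17 steps. Longest linear sequence: 10 steps (steps 1–8, 16, 17).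

Most likely to fail, first: step 17. The closure has no precedent on a C40 polyene, and 6-ring closure or retro-dehydro products may compete. The fallback sets out from 15 and from 10 with 16, and comes back at 21. Ring B is built before the chain is complete and the ylidene bond is made by condensation instead of oxidation. Transesterification of 15 with allyl alcohol (Ti(OiPr)4, 80 °C) gives the allyl ester F1. Ring-closing metathesis with the second-generation Grubbs catalyst (H2IMes)(PCy3)Cl2Ru=CHPh (toluene, 80 °C) gives the 3-substituted butenolide F2. Wittig reaction of 10 with excess 16 (NaOMe) gives the C25 hydroxy aldehyde F3. F2 and F3 are joined in one flask by vinylogous Mukaiyama aldol addition (TBSOTf, iPr2NEt, CH2Cl2, −78 °C) to the silyl aldol adduct F4, which DBU converts by elimination into the bis-silyl ether F5, and HF·pyridine then gives 21.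

Second: step 13. It relies on matched double stereodifferentiation on a hindered isophorone-type enone. The fallback sets out from 14 and comes back at 15. Luche reduction (NaBH4, CeCl3·7H2O, MeOH, −40 °C) gives the racemic trans alcohol F6 by substrate control (hydride anti to the axial C-1' methyl). Lipase PS with vinyl acetate then acylates the (1S,4S)-enantiomer to the acetate F7 and leaves 15, which is separated by chromatography.

Third: step 15. β-Hydride elimination towards C-8' and loss of the polyenyl iodide are the dangers. The fallback sets out from 15 and 16 and comes back at 18; it makes the C-10'–C-11' bond by Suzuki–Miyaura coupling instead. Tsuji–Wacker acetalisation of the acrylate 15 (PdCl2(MeCN)2, CuCl, O2, MeOH) gives the β,β-dimethoxy ester F8. Hydrolysis (aqueous oxalic acid) gives the formyl ester F9, whose enol is O-triflated (PhNTf2, K2CO3, DMF) to the β-triflyloxy acrylate F10. Takai–Utimoto boryl-olefination of 16 (Cl2CHBpin, CrCl2, LiI) gives the alkenyl boronate F11. Coupling of F10 with F11 (Pd(PPh3)4, K3PO4, dioxane/H2O) gives 18, together with some of its 2Z isomer, which is equally usable.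

**Further compounds**

F1 | step 17 | allyl 4-[(1R,4R)-4-hydroxy-2,6,6-trimethylcyclohex-2-en-1-yl]-2-methylidenebutanoate | CC1=C[C@H](O)CC(C)(C)[C@H]1CCC(=C)C(=O)OCC=C
F2 | step 17 | 3-{2-[(1R,4R)-4-hydroxy-2,6,6-trimethylcyclohex-2-en-1-yl]ethyl}furan-2(5H)-one | CC1=C[C@H](O)CC(C)(C)[C@H]1CCC1=CCOC1=O
F3 | step 17 | (3R)-3-hydroxy-12'-apo-β-caroten-12'-al | O=C/C(C)=C/C=C/C=C(C)/C=C/C=C(C)/C=C/C1=C(C)C[C@@H](O)CC1(C)C
F4 | step 17 | tris-O-TBS vinylogous aldol adduct of F2 and F3 (C-11'/C-12' epimers, not isolated) | CC1=C[C@H](O[Si](C)(C)C(C)(C)C)CC(C)(C)[C@H]1CCC1=CC(OC1=O)C(O[Si](C)(C)C(C)(C)C)/C(C)=C/C=C/C=C(C)/C=C/C=C(C)/C=C/C1=C(C)C[C@@H](O[Si](C)(C)C(C)(C)C)CC1(C)C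
F5 | step 17 | 3,3'-bis-O-(tert-butyldimethylsilyl) ether of 21 | CC1=C[C@H](O[Si](C)(C)C(C)(C)C)CC(C)(C)[C@H]1CCC1=C/C(=C/C(C)=C/C=C/C=C(C)/C=C/C=C(C)/C=C/C2=C(C)C[C@@H](O[Si](C)(C)C(C)(C)C)CC2(C)C)OC1=O
F6 | step 13 | racemic trans-methyl 4-(4-hydroxy-2,6,6-trimethylcyclohex-2-en-1-yl)-2-methylidenebutanoate (1R,4R and 1S,4S) | CC1=C[C@H](O)CC(C)(C)[C@H]1CCC(=C)C(=O)OC.CC1=C[C@@H](O)CC(C)(C)[C@@H]1CCC(=C)C(=O)OC
F7 | step 13 | methyl 4-[(1S,4S)-4-acetoxy-2,6,6-trimethylcyclohex-2-en-1-yl]-2-methylidenebutanoate | CC1=C[C@@H](OC(C)=O)CC(C)(C)[C@@H]1CCC(=C)C(=O)OC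
F8 | step 15 | methyl 2-(dimethoxymethyl)-4-[(1R,4R)-4-hydroxy-2,6,6-trimethylcyclohex-2-en-1-yl]butanoate (C-2 epimers) | CC1=C[C@H](O)CC(C)(C)[C@H]1CCC(C(OC)OC)C(=O)OC
F9 | step 15 | methyl 2-formyl-4-[(1R,4R)-4-hydroxy-2,6,6-trimethylcyclohex-2-en-1-yl]butanoate (keto/enol, not isolated) | CC1=C[C@H](O)CC(C)(C)[C@H]1CCC(C=O)C(=O)OC
F10 | step 15 | methyl 4-[(1R,4R)-4-hydroxy-2,6,6-trimethylcyclohex-2-en-1-yl]-2-{[(trifluoromethanesulfonyl)oxy]methylidene}butanoate (E/Z mixture) | CC1=C[C@H](O)CC(C)(C)[C@H]1CCC(=COS(=O)(=O)C(F)(F)F)C(=O)OC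
F11 | step 15 | (2E,4E,6E,8E)-2,7-dimethyl-9-(4,4,5,5-tetramethyl-1,3,2-dioxaborolan-2-yl)nona-2,4,6,8-tetraenal | CC1(C)OB(/C=C/C(C)=C/C=C/C=C(C)/C=O)OC1(C)C
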